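- Monomer is conserved, so once the feed is over each charge splits into free monomer, monomer in chains and a gap.

| setting | alpha | gamma | epsilon | dawn | midnight |
|---|---|---|---|---|---|
| free monomer | 0.52 M (fed, over 8.0 min) | 0.75 M (fed, over 8.0 min) | 0.84 M (fed, over 8.0 min) | 0.50 M (fed, over 8.0 min) | 1.0 M (fed, over 8.0 min) |
| protic impurity | 0.25 M | 0.25 M | 0.25 M | 0.250 M | 0.250 M |
| initiator | 4 mM | 4 mM | 4 mM | 4.0 mM | 4.0 mM |
| remark | run made earlier; the fed solution adds 0.20 times the starting volume | run made earlier; the fed solution adds 0.20 times the starting volume | run made earlier; the fed solution adds 0.20 times the starting volume | the fed solution adds 0.20 times the starting volume | the fed solution adds 0.20 times the starting volume |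
| time |  |  |  | 50 min | 50 min |

- alpha (time / min: monomer in chains / %, free monomer / %): 4.00: 21.6, 17.5; 12.0: 55.4, 13.6; 25.0: 59.1, 3.7; 40.0: 59.5, 2.0
- gamma (time / min: monomer in chains / %, free monomer / %): 3.00: 15.7, 15.3; 6.00: 35.4, 24.8; 15.0: 59.2, 11.7; 40.0: 61.7, 5.9
- epsilon (time / min: monomer in chains / %, free monomer / %): 4.00: 21.8, 19.2; 12.0: 58.2, 17.5; 25.0: 63.5, 8.2; 40.0: 65.0, 6.5

(scatter of a reading: 0.5 percentage points)

- charges are per starting volume, the dose included; the dosed solution carries all of it
- the average divides the monomer in chains by the number of chains, living and dead together; two radicals that join make one chain
- what was read earlier has a scatter of 0.5 percentage points, one standard deviation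
- the earlier runs do not show the number of chains; that part of a forecast is a guess
- percentages count the whole charge, also what has not yet gone in

1. which of the two ends with the longer chains by the average number of monomer units in a chain (living and dead chains, two that joined counted as one) ("neither" if they lie within 10 %) (dawn / midnight / neither)
2. average number of monomer units in a chain (living and dead chains, two that joined counted as one) at the end, dawn
3. average number of monomer units in a chain (living and dead chains, two that joined counted as one) at the end, midnight

- In the gamma run, the charge minus free monomer minus monomer in chains at the last reading was 0.243 M. I named this gap the toll, T.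
- The epsilon run, with its larger charge, gave 0.239 M. So T stayed close to the 0.25 M of protic impurity.
- The leaner alpha run gave 0.200 M.
- The runs show no chain number, so I guessed. I assumed that each initiator gives two radicals and that two radicals make one chain, so I took one chain per initiator, 4.0 mM. That guess served both flasks.
- My first round took the charge minus T as u, the monomer in chains. This gave 0.257 M for dawn and 0.757 M for midnight.
- In my second round I put back what the nearest runs showed: the alpha toll and free share for dawn, the gamma toll and the epsilon free share for midnight. This gave u = 0.290 M for dawn and 0.692 M for midnight, so lengths of 72.5 and 173.
- Then I turned the question round. With equal chains, my dawn figure and the epsilon free share, "neither" needed T at midnight to reach 0.616 M, more than the impurity charge. With my figures for u, midnight otherwise needed twice the chains of dawn from the same initiator charge.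
- The forecast said midnight, with 74 for dawn and 171 for midnight, close to my figures but not the same. Its ground was: “Lean charges lose a large share; rich charges lose only a fixed amount.”
- The flask gave midnight, with 73.7 for dawn and 165 for midnight.

    initiator → 2 initiating radical (k = 0.00560 s⁻¹)
    free monomer + initiating radical → growing radical + monomer in chains (k = 24000 M⁻¹ s⁻¹)
    free monomer + growing radical → monomer in chains + growing radical, rate k3*[growing radical]*[free monomer] (k = 5800 M⁻¹ s⁻¹)
    2 growing radical → dead chain (k = 5.40 × 10⁶ M⁻¹ s⁻¹)
    protic impurity + free monomer → quenched substrate (k = 0.0180 M⁻¹ s⁻¹)

- Midnight held 0.249 M of quenched substrate at the end, against the gamma toll of 0.243 M. Protic impurity was the limiting reagent of the quench in midnight, with 0.28 % of its charge left and 9.0 % of the free monomer charge left.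
- A neighbour flask, like midnight but with 1.7 M of free monomer, kept 13 % free at the end. Its charge less that free part and less T gives 1.24 M in chains and a length of 309. The neighbour flask stood at 306.
- In midnight at 5.78 min, chain growth took free monomer 2.5 times as fast as the protic impurity did.
- In midnight at 50.0 min, the half-life of free monomer by growth was 62 h, and 9.0 % of the charge was still free.

The runs are calculated with constants of no real substance.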